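**Retrosynthetic overview**
- The E-enyne is made last from a C6 allyl group (cross-metathesis with crotonaldehyde, then Colvin homologation) on the dibromide 19.
- The oxocane (O7, C7–C13) of the 2,7-dioxabicyclo[4.2.2]decane is disconnected to the oxepane (O7, C7–C12) of the 2,6-dioxabicyclo[3.2.2]nonane 17. The enabling feature is that ring oxygen O7 is β to the exocyclic C13 sulfonate and can stand antiperiplanar to it, so it closes an oxiranium ion (O7, C12, C13) that bromide opens at C12: a one-atom ring expansion that sets C12–Br and C13–O7.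
- The oxepane comes from 7-exo opening of a (12S,13S)-epoxide (Shi epoxidation of an E-alkene) by the C7 hydroxyl of a 2,3,5,6-tetrasubstituted oxane.
- The oxane (O6, C6–C10) comes from Achmatowicz rearrangement of an (R)-furyl carbinol made from (3E)-hex-3-enoic acid and furan; C6 is set by trans C-allylation, C7 by conjugate borylation/oxidation, C9 by ketone reduction and bromide inversion.
- Ring order: oxane, then bridging oxepane, then oxocane by ring expansion.

Key step: step 14

Remark: positions follow the C15 chain of the target (C1 = alkyne terminus, C15 = methyl); O6 joins C6 and C10, O7 joins C7 and C13 in the target. The L-fructose-derived Shi ketone is assumed to be purchasable (otherwise it is made from L-sorbose).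

**Step 1**
Reactants: 1 (3E)-hex-3-enoic acid; 2 furan
Product: 4 (3E)-1-(furan-2-yl)hex-3-en-1-one, via mixed anhydride 3 (not isolated)
Conditions: (CF3CO)2O, furan (excess), CH2Cl2, 0 °C → rt; NaHCO3 work-up
Reagents that add atoms: none
Why: Friedel–Crafts acylation of furan at C2 by the mixed trifluoroacetic anhydride; the base-free medium should keep the E β,γ-alkene out of conjugation.

**Step 2**
Reactants: 4 (3E)-1-(furan-2-yl)hex-3-en-1-one
Product: 5 (1R,3E)-1-(furan-2-yl)hex-3-en-1-ol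
Conditions: (S)-2-methyl-CBS-oxazaborolidine (0.2 equiv), catecholborane, toluene, −78 °C
Reagents that add atoms: none
Why: Corey–Bakshi–Shibata reduction with the furyl group as the large substituent should give the (R)-carbinol (C10), and catecholborane at low temperature does not hydroborate the alkene.

**Step 3**
Reactants: 5 (1R,3E)-1-(furan-2-yl)hex-3-en-1-ol
Product: 6 (2R)-6-hydroxy-2-[(2E)-pent-2-en-1-yl]-2H-pyran-3(6H)-one (both anomers)
Conditions: NBS, NaHCO3, NaOAc, THF/H2O (4:1), 0 °C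
Reagents that add atoms: water (O)
Why: Achmatowicz rearrangement builds the oxane ring (O6, C6–C10) with C10 untouched; the furan is oxidised far faster than the isolated alkene.

**Step 4**
Reactants: 6 (2R)-6-hydroxy-2-[(2E)-pent-2-en-1-yl]-2H-pyran-3(6H)-one
Product: 7 (6R)-5-oxo-6-[(2E)-pent-2-en-1-yl]-5,6-dihydro-2H-pyran-2-yl acetate (both anomers)
Conditions: Ac2O, pyridine, DMAP (cat.), CH2Cl2, 0 °C
Reagents that add atoms: acetic anhydride (CC(=O)OC(C)=O)
Why: Acylation of the lactol hydroxyl installs the anomeric leaving group for C-glycosylation.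

**Step 5**
Reactants: 7 (6R)-5-oxo-6-[(2E)-pent-2-en-1-yl]-5,6-dihydro-2H-pyran-2-yl acetate
Product: 8 (2R,6R)-2-[(2E)-pent-2-en-1-yl]-6-(prop-2-en-1-yl)-2H-pyran-3(6H)-one (2,6-trans)
Conditions: allyltrimethylsilane, BF3·OEt2, CH2Cl2, −78 → −30 °C
Reagents that add atoms: allyltrimethylsilane (C=CC[Si](C)(C)C)
Why: Hosomi–Sakurai C-glycosylation of the Achmatowicz acetate; axial attack on the oxocarbenium ion anti to the C10 substituent should set C6 trans to C10.

**Step 6**
Reactants: 8 (2R,6R)-2-[(2E)-pent-2-en-1-yl]-6-(prop-2-en-1-yl)-2H-pyran-3(6H)-one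
Product: 10 (2R,5S,6R)-5-hydroxy-2-[(2E)-pent-2-en-1-yl]-6-(prop-2-en-1-yl)oxan-3-one, via β-boryl ketone 9 (not isolated)
Conditions: B2pin2, CuCl (5 mol %), Xantphos (5 mol %), NaOt-Bu (8 mol %), MeOH (2 equiv), THF, 0 °C; then NaBO3·4H2O, THF/H2O, 0 °C → rt
Reagents that add atoms: sodium perborate ([Na+].[O-]OB=O; the new oxygen); bis(pinacolato)diboron (CC1(C)OB(OC1(C)C)B1OC(C)(C)C(C)(C)O1; boron of intermediate 9 only)
Why: Copper-catalysed conjugate borylation puts boron on C7 anti to the adjacent C6 allyl group, and perborate oxidation with retention gives the C7 hydroxyl trans to C6; low alkoxide loading and temperature should limit enolisation at C10.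

**Step 7**
Reactants: 10 (2R,5S,6R)-5-hydroxy-2-[(2E)-pent-2-en-1-yl]-6-(prop-2-en-1-yl)oxan-3-one
Product: 11 (2R,5S,6R)-2-[(2E)-pent-2-en-1-yl]-6-(prop-2-en-1-yl)-5-[(triethylsilyl)oxy]oxan-3-one
Conditions: Et3SiCl, imidazole, DMF, 0 °C
Reagents that add atoms: chlorotriethylsilane (CC[Si](Cl)(CC)CC)
Why: Mild silylation masks the C7 hydroxyl so that only the C9 oxygen is brominated later.

**Step 8**
Reactants: 11 (2R,5S,6R)-2-[(2E)-pent-2-en-1-yl]-6-(prop-2-en-1-yl)-5-[(triethylsilyl)oxy]oxan-3-one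
Product: 12 (2R,3R,5S,6R)-2-[(2E)-pent-2-en-1-yl]-6-(prop-2-en-1-yl)-5-[(triethylsilyl)oxy]oxan-3-ol
Conditions: LiBH(s-Bu)3, THF, −78 °C
Reagents that add atoms: none
Why: The bulky hydride should attack the ketone from the face opposite the C10 side chain and the C7 silyloxy group, giving the C9 alcohol cis to both.

**Step 9**
Reactants: 12 (2R,3R,5S,6R)-2-[(2E)-pent-2-en-1-yl]-6-(prop-2-en-1-yl)-5-[(triethylsilyl)oxy]oxan-3-ol
Product: 13 triethyl({(2R,3S,5S,6R)-5-bromo-6-[(2E)-pent-2-en-1-yl]-2-(prop-2-en-1-yl)oxan-3-yl}oxy)silane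
Conditions: CBr4, P(n-Oct)3, 1-methylcyclohexene, toluene, 70 °C
Reagents that add atoms: carbon tetrabromide (BrC(Br)(Br)Br)
Why: Appel bromination in the trioctylphosphine variant used for hindered secondary alcohols next to ring oxygens; SN2 inversion sets C9–Br trans to the C10 substituent.

**Step 10**
Reactants: 13 triethyl({(2R,3S,5S,6R)-5-bromo-6-[(2E)-pent-2-en-1-yl]-2-(prop-2-en-1-yl)oxan-3-yl}oxy)silane
Product: 14 (2R,3S,5S,6R)-5-bromo-6-[(2E)-pent-2-en-1-yl]-2-(prop-2-en-1-yl)oxan-3-ol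
Conditions: PPTS, MeOH, 0 °C → rt
Reagents that add atoms: none
Why: Mild acidic methanolysis removes the triethylsilyl ether without touching the secondary bromide or the alkenes.

**Step 11**
Reactants: 14 (2R,3S,5S,6R)-5-bromo-6-[(2E)-pent-2-en-1-yl]-2-(prop-2-en-1-yl)oxan-3-ol
Product: 15 (2R,3S,5S,6R)-5-bromo-6-{[(2S,3S)-3-ethyloxiran-2-yl]methyl}-2-(prop-2-en-1-yl)oxan-3-ol
Conditions: L-fructose-derived Shi ketone (0.3 equiv), KHSO5 (as Oxone, 2KHSO5·KHSO4·K2SO4), K2CO3, Bu4NHSO4, Na2B4O7/Na2EDTA buffer, MeCN/CH2(OMe)2/H2O, 0 °C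
Reagents that add atoms: potassium peroxymonosulfate ([K+].[O-]S(=O)(=O)OO)
Why: Shi epoxidation; the enantiomer of the usual D-fructose ketone (which gives R,R epoxides from trans-dialkyl alkenes) should give the (12S,13S)-epoxide under reagent control and leave the terminal allyl alkene alone.

**Step 12**
Reactants: 15 (2R,3S,5S,6R)-5-bromo-6-{[(2S,3S)-3-ethyloxiran-2-yl]methyl}-2-(prop-2-en-1-yl)oxan-3-ol
Product: 16 (1S)-1-[(1S,3R,5R,7R,9S)-9-bromo-7-(prop-2-en-1-yl)-2,6-dioxabicyclo[3.2.2]nonan-3-yl]propan-1-ol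
Conditions: (±)-camphorsulfonic acid (0.2 equiv), CH2Cl2, 0 °C → rt
Reagents that add atoms: none
Why: Acid-catalysed 7-exo-tet epoxide opening by the C7 hydroxyl (cis to the C10 side chain, so the oxane can bridge in a boat) inverts C12 to R, closes the oxepane and frees the C13 hydroxyl; exo opening should be preferred over 8-endo.

**Step 13**
Reactants: 16 (1S)-1-[(1S,3R,5R,7R,9S)-9-bromo-7-(prop-2-en-1-yl)-2,6-dioxabicyclo[3.2.2]nonan-3-yl]propan-1-ol
Product: 17 (1S)-1-[(1S,3R,5R,7R,9S)-9-bromo-7-(prop-2-en-1-yl)-2,6-dioxabicyclo[3.2.2]nonan-3-yl]propyl chloromethanesulfonate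
Conditions: ClCH2SO2Cl, pyridine, CH2Cl2, 0 °C
Reagents that add atoms: chloromethanesulfonyl chloride (ClCS(Cl)(=O)=O)
Why: O-Sulfonylation with retention at C13 installs the chloromethanesulfonate, an isolable leaving group of the kind used for oxiranium-mediated ether ring expansions.

**Step 14**
Reactants: 17 (1S)-1-[(1S,3R,5R,7R,9S)-9-bromo-7-(prop-2-en-1-yl)-2,6-dioxabicyclo[3.2.2]nonan-3-yl]propyl chloromethanesulfonate
Product: 19 (1S,3R,4S,6R,8R,10S)-4,10-dibromo-3-ethyl-8-(prop-2-en-1-yl)-2,7-dioxabicyclo[4.2.2]decane, via bridged oxiranium ion 18 (not isolated)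
Conditions: LiBr (5 equiv), 2,6-di-tert-butylpyridine, (CF3)2CHOH, 40 °C
Reagents that add atoms: lithium bromide ([Li+].[Br-])
Why: Proposed new method: in the strongly ionising, weakly nucleophilic solvent the C13 sulfonate is expelled by backside attack of the oxepane oxygen O7 (3-exo-tet closure, inversion at C13) to give oxiranium ion 18, and bromide then cleaves the endocyclic C12–O7 bond anti to O7 (inversion at C12), so O7 has moved from C12 to C13 and the seven-membered ring has become the oxocane. The closest known reaction types are the zinc-acetate-promoted ring expansion of 2-(1-sulfonyloxyalkyl)oxolanes and oxanes through bicyclic oxiranium ions (5→6 and 6→7, acetate as nucleophile) and the oxiranium-mediated 1,2-shift of bromide in 2-(1-bromoalkyl) cyclic ethers; new here are the 7→8 size, the bridged frame and bromide as the capturing nucleophile. Both new stereocentres are set stereospecifically, C13 (R) by the intramolecular SN2 of O7 and C12 (S) by anti opening with bromide, so the (12R,13S) precursor maps onto the (12S,13R) product. The step needs anchimeric ionisation to outrun direct SN2 of bromide at C13; this is secured by the solvent (hydrogen-bonded, poorly nucleophilic bromide and strong assistance to sulfonate departure) and by the freely rotating exocyclic C12–C13 bond, which lets O7 stand antiperiplanar to the leaving group. It also needs opening at C12 and not at C13, which is the preferred mode in the known 5→6 and 6→7 cases and should be helped here by release of the boat strain of the [3.2.2] skeleton on passing to [4.2.2]. The C9 bromide is a much poorer nucleofuge than the sulfonate and should survive a short reaction time.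

**Step 15**
Reactants: 19 (1S,3R,4S,6R,8R,10S)-4,10-dibromo-3-ethyl-8-(prop-2-en-1-yl)-2,7-dioxabicyclo[4.2.2]decane
Product: 20 (2E)-4-[(1S,3R,4S,6R,8R,10S)-4,10-dibromo-3-ethyl-2,7-dioxabicyclo[4.2.2]decan-8-yl]but-2-enal
Conditions: crotonaldehyde (5 equiv), second-generation Hoveyda–Grubbs catalyst RuCl2(H2IMes)(=CH-C6H4-2-Oi-Pr) (5 mol %), CH2Cl2, 40 °C
Reagents that add atoms: crotonaldehyde (C/C=C/C=O)
Why: Olefin cross-metathesis of the terminal alkene with the electron-poor enal partner should give the E-enal selectively, and the secondary bromides are inert to the ruthenium carbene.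

**Step 16**
Reactants: 20 (2E)-4-[(1S,3R,4S,6R,8R,10S)-4,10-dibromo-3-ethyl-2,7-dioxabicyclo[4.2.2]decan-8-yl]but-2-enal
Product: 21 (1S,3R,4S,6R,8R,10S)-4,10-dibromo-3-ethyl-8-[(2E)-pent-2-en-4-yn-1-yl]-2,7-dioxabicyclo[4.2.2]decane (target)
Conditions: Me3SiCHN2, LiN(i-Pr)2, THF, −78 → 0 °C
Reagents that add atoms: (trimethylsilyl)diazomethane (C[Si](C)(C)C=[N+]=[N-])
Why: Colvin homologation: addition of lithiated trimethylsilyldiazomethane, Peterson-type elimination and 1,2-hydrogen shift of the alkylidene carbene turn the aldehyde into the terminal alkyne while keeping the E-alkene; the low temperature spares the secondary bromides.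

**Compound list**
1 | (3E)-hex-3-enoic acid | CC/C=C/CC(=O)O | starting material
2 | furan | c1ccoc1 | starting material
3 | (3E)-hex-3-enoic trifluoroacetic anhydride | CC/C=C/CC(=O)OC(=O)C(F)(F)F | intermediate (not isolated)
4 | (3E)-1-(furan-2-yl)hex-3-en-1-one | CC/C=C/CC(=O)c1ccco1 | intermediate
5 | (1R,3E)-1-(furan-2-yl)hex-3-en-1-ol | O[C@H](C/C=C/CC)c1ccco1 | intermediate
6 | (2R)-6-hydroxy-2-[(2E)-pent-2-en-1-yl]-2H-pyran-3(6H)-one (both anomers) | OC1O[C@H](C/C=C/CC)C(=O)C=C1 | intermediate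
7 | (6R)-5-oxo-6-[(2E)-pent-2-en-1-yl]-5,6-dihydro-2H-pyran-2-yl acetate (both anomers) | CC(=O)OC1O[C@H](C/C=C/CC)C(=O)C=C1 | intermediate
8 | (2R,6R)-2-[(2E)-pent-2-en-1-yl]-6-(prop-2-en-1-yl)-2H-pyran-3(6H)-one | C=CC[C@H]1O[C@H](C/C=C/CC)C(=O)C=C1 | intermediate
9 | (2R,5S,6R)-2-[(2E)-pent-2-en-1-yl]-6-(prop-2-en-1-yl)-5-(4,4,5,5-tetramethyl-1,3,2-dioxaborolan-2-yl)oxan-3-one | C=CC[C@H]1O[C@H](C/C=C/CC)C(=O)C[C@@H]1B2OC(C)(C)C(C)(C)O2 | intermediate (not isolated)
10 | (2R,5S,6R)-5-hydroxy-2-[(2E)-pent-2-en-1-yl]-6-(prop-2-en-1-yl)oxan-3-one | C=CC[C@H]1O[C@H](C/C=C/CC)C(=O)C[C@@H]1O | intermediate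
11 | (2R,5S,6R)-2-[(2E)-pent-2-en-1-yl]-6-(prop-2-en-1-yl)-5-[(triethylsilyl)oxy]oxan-3-one | C=CC[C@H]1O[C@H](C/C=C/CC)C(=O)C[C@@H]1O[Si](CC)(CC)CC | intermediate
12 | (2R,3R,5S,6R)-2-[(2E)-pent-2-en-1-yl]-6-(prop-2-en-1-yl)-5-[(triethylsilyl)oxy]oxan-3-ol | C=CC[C@H]1O[C@H](C/C=C/CC)[C@H](O)C[C@@H]1O[Si](CC)(CC)CC | intermediate
13 | triethyl({(2R,3S,5S,6R)-5-bromo-6-[(2E)-pent-2-en-1-yl]-2-(prop-2-en-1-yl)oxan-3-yl}oxy)silane | C=CC[C@H]1O[C@H](C/C=C/CC)[C@@H](Br)C[C@@H]1O[Si](CC)(CC)CC | intermediate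
14 | (2R,3S,5S,6R)-5-bromo-6-[(2E)-pent-2-en-1-yl]-2-(prop-2-en-1-yl)oxan-3-ol | C=CC[C@H]1O[C@H](C/C=C/CC)[C@@H](Br)C[C@@H]1O | intermediate
15 | (2R,3S,5S,6R)-5-bromo-6-{[(2S,3S)-3-ethyloxiran-2-yl]methyl}-2-(prop-2-en-1-yl)oxan-3-ol | C=CC[C@H]1O[C@H](C[C@@H]2O[C@H]2CC)[C@@H](Br)C[C@@H]1O | intermediate
16 | (1S)-1-[(1S,3R,5R,7R,9S)-9-bromo-7-(prop-2-en-1-yl)-2,6-dioxabicyclo[3.2.2]nonan-3-yl]propan-1-ol | C=CC[C@H]1O[C@@H]2C[C@H]([C@@H](O)CC)O[C@H]1C[C@@H]2Br | intermediate
17 | (1S)-1-[(1S,3R,5R,7R,9S)-9-bromo-7-(prop-2-en-1-yl)-2,6-dioxabicyclo[3.2.2]nonan-3-yl]propyl chloromethanesulfonate | C=CC[C@H]1O[C@@H]2C[C@H]([C@@H](OS(=O)(=O)CCl)CC)O[C@H]1C[C@@H]2Br | intermediate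
18 | bridged oxiranium ion (O7 bonded to C7, C12 and C13) as its chloromethanesulfonate ion pair | C=CC[C@H]1O[C@@H]2C[C@@H]3[C@@H](CC)[O+]3[C@H]1C[C@@H]2Br.[O-]S(=O)(=O)CCl | intermediate (not isolated)
19 | (1S,3R,4S,6R,8R,10S)-4,10-dibromo-3-ethyl-8-(prop-2-en-1-yl)-2,7-dioxabicyclo[4.2.2]decane | C=CC[C@H]1O[C@@H]2C[C@H](Br)[C@@H](CC)O[C@H]1C[C@@H]2Br | intermediate
20 | (2E)-4-[(1S,3R,4S,6R,8R,10S)-4,10-dibromo-3-ethyl-2,7-dioxabicyclo[4.2.2]decan-8-yl]but-2-enal | O=C/C=C/C[C@H]1O[C@@H]2C[C@H](Br)[C@@H](CC)O[C@H]1C[C@@H]2Br | intermediate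
21 | (1S,3R,4S,6R,8R,10S)-4,10-dibromo-3-ethyl-8-[(2E)-pent-2-en-4-yn-1-yl]-2,7-dioxabicyclo[4.2.2]decane | C#C/C=C/C[C@H]1O[C@@H]2C[C@H](Br)[C@@H](CC)O[C@H]1C[C@@H]2Br | target

**Step count and risks**
Total step count: 16. Longest linear sequence: 16 steps (from 1 and 2 to 21).

Steps most likely to fail:

1. Step 14. Bromide may displace the sulfonate directly at C13 before O7 participates, or the oxiranium ion may be opened at C13 so that no ring expansion occurs. The fallback separates ring expansion from bromide introduction and uses known reaction types. From 17, the established zinc acetate protocol for oxiranium ring expansion (Zn(OAc)2, AcOH/H2O, 60 °C; documented for oxolane→oxane and oxane→oxepane) should give (1S,3R,4S,6R,8R,10S)-10-bromo-3-ethyl-8-(prop-2-en-1-yl)-2,7-dioxabicyclo[4.2.2]decan-4-yl acetate F1. Methanolysis (K2CO3, MeOH) gives the corresponding 4-ol F2. Mitsunobu inversion (4-nitrobenzoic acid, PPh3, diisopropyl azodicarboxylate, THF) gives the (4R)-configured 4-nitrobenzoate F3, and a second methanolysis gives the (4R)-alcohol F4. Appel bromination with inversion (CBr4, P(n-Oct)3, toluene, 70 °C), as practised on 3-hydroxyoxocanes of this natural-product class, returns to the route at 19.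

2. Step 12. The epoxide opening may leak to the 8-endo mode, or the bridging cyclisation through a boat oxane may be so slow that intermolecular opening competes. Fallback: from 14, bromoetherification with 2,4,4,6-tetrabromocyclohexa-2,5-dienone in CH2Cl2 at low temperature should give, by anti addition across the E-alkene in the 7-exo mode, (1S,3R,5R,7R,9S)-9-bromo-3-[(1S)-1-bromopropyl]-7-(prop-2-en-1-yl)-2,6-dioxabicyclo[3.2.2]nonane F5. Face selectivity is substrate-controlled and would have to be established; the C12/C13 epimeric pair should be separable. Warming F5 with LiBr in (CF3)2CHOH (or catalytic ZnBr2) should move the bromide from C13 to C12 through the same oxiranium ion 18, returning to the route at 19 and by-passing 15–17.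

3. Step 9. During displacement of the oxyphosphonium group, E2 elimination or participation of ring oxygen O6 (ring contraction to an oxolane) may compete with SN2 inversion. Fallback: from 12, sulfonylation (ClCH2SO2Cl, pyridine, CH2Cl2, 0 °C) gives the isolable (2R,3R,5S,6R)-2-[(2E)-pent-2-en-1-yl]-6-(prop-2-en-1-yl)-5-[(triethylsilyl)oxy]oxan-3-yl chloromethanesulfonate F6. Displacement with LiBr in DMF at 40–60 °C is a two-stage SN2 through a defined sulfonate and returns to the route at 13.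

**Further compounds**
F1 | step 14 | (1S,3R,4S,6R,8R,10S)-10-bromo-3-ethyl-8-(prop-2-en-1-yl)-2,7-dioxabicyclo[4.2.2]decan-4-yl acetate | C=CC[C@H]1O[C@@H]2C[C@H](OC(C)=O)[C@@H](CC)O[C@H]1C[C@@H]2Br
F2 | step 14 | (1S,3R,4S,6R,8R,10S)-10-bromo-3-ethyl-8-(prop-2-en-1-yl)-2,7-dioxabicyclo[4.2.2]decan-4-ol | C=CC[C@H]1O[C@@H]2C[C@H](O)[C@@H](CC)O[C@H]1C[C@@H]2Br
F3 | step 14 | (1S,3R,4R,6R,8R,10S)-10-bromo-3-ethyl-8-(prop-2-en-1-yl)-2,7-dioxabicyclo[4.2.2]decan-4-yl 4-nitrobenzoate | C=CC[C@H]1O[C@@H]2C[C@@H](OC(=O)c3ccc(cc3)[N+](=O)[O-])[C@@H](CC)O[C@H]1C[C@@H]2Br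
F4 | step 14 | (1S,3R,4R,6R,8R,10S)-10-bromo-3-ethyl-8-(prop-2-en-1-yl)-2,7-dioxabicyclo[4.2.2]decan-4-ol | C=CC[C@H]1O[C@@H]2C[C@@H](O)[C@@H](CC)O[C@H]1C[C@@H]2Br
F5 | step 12 | (1S,3R,5R,7R,9S)-9-bromo-3-[(1S)-1-bromopropyl]-7-(prop-2-en-1-yl)-2,6-dioxabicyclo[3.2.2]nonane | C=CC[C@H]1O[C@@H]2C[C@H]([C@@H](Br)CC)O[C@H]1C[C@@H]2Br
F6 | step 9 | (2R,3R,5S,6R)-2-[(2E)-pent-2-en-1-yl]-6-(prop-2-en-1-yl)-5-[(triethylsilyl)oxy]oxan-3-yl chloromethanesulfonate | C=CC[C@H]1O[C@H](C/C=C/CC)[C@H](OS(=O)(=O)CCl)C[C@@H]1O[Si](CC)(CC)CC
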